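**Retrosynthetic overview**
1. Target 9 ⇒ C–O: acylation of the last primary OH of mono-isobutyrate 7 with (S)-2-methylbutanoic anhydride 8, which brings the side-chain stereocentre from the chiral pool.
2. 7 ⇒ C–O: enantiotopic-group-selective (lipase) isobutyrylation of the prochiral triol 5; this sets the carbinol stereocentre.
3. 5 ⇒ 2 × C–C: both CH2OH arms are cut off at once, giving the ester carbon of methyl 4-methylsalicylate 1 (electrophile) and two hydroxymethyl-anion equivalents, the silylmethyl Grignard reagent 3 (a carbon that is normally the electrophilic formaldehyde carbon, used here as the nucleophile); C–Si is then oxidised to C–OH.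
4. No ring is formed; the benzene ring is bought with 1.

Assumption: the lipase in step 2 acylates the enantiotopic CH2OH group that gives (R)-7. This sense must be confirmed on the first run; the fallback for step 2 covers the opposite outcome.

**Step 1**
Reactants: 1 methyl 2-hydroxy-4-methylbenzoate; 2 (chloromethyl)(isopropoxy)dimethylsilane
Product: 5 2-(2-hydroxy-4-methylphenyl)propane-1,2,3-triol, via silylmethyl Grignard reagent 3 (not isolated), via bis-silyl carbinol 4 (not isolated)
Conditions: 2 (5 equiv), Mg, THF, 45 °C; CeCl3 (5 equiv), THF, −78 °C, then 1, −78 °C → rt; aq. NaHCO3, filter off salts (no acid, no silica); then 30% H2O2, KF, KHCO3, THF/MeOH, rt → 40 °C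
Reagents that add atoms: hydrogen peroxide, OO
Why: Proposed new method: double nucleophilic hydroxymethylation of an ester, in which the α-silyl carbanion 3 (a hydroxymethyl-anion equivalent) adds twice to the ester carbonyl after one equivalent has deprotonated the phenol, cerium suppresses enolisation of the intermediate α-silyl ketone, the magnesium β-silyl alkoxide does not undergo Peterson elimination, and Tamao–Fleming oxidation then turns both C–Si bonds into C–OH; the closest known reactions are the nucleophilic hydroxymethylation of ketones with this same Grignard reagent and the CeCl3-promoted double addition of Me3SiCH2MgCl to esters; no stereocentre is formed because C-2 of 5 is prochiral.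

**Step 2**
Reactants: 5 2-(2-hydroxy-4-methylphenyl)propane-1,2,3-triol; 6 2-methylpropanoic (isobutyric) anhydride
Product: 7 (R)-2,3-dihydroxy-2-(2-hydroxy-4-methylphenyl)propyl 2-methylpropanoate
Conditions: immobilised Burkholderia cepacia lipase (Amano PS-IM), 6 (1.1 equiv), THF/MTBE 1:4, 20 °C, stop when 5 is consumed; filter, use at once
Reagents that add atoms: none
Why: Lipase-catalysed desymmetrisation of a prochiral 2,2-disubstituted propane-1,3-diol, in which the enzyme active site distinguishes the two enantiotopic CH2OH groups and so sets the (R) carbinol centre, while the phenol and the tertiary OH are not lipase substrates and the neutral medium avoids the acyl migration that would racemise 7.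

**Step 3**
Reactants: 7 (R)-2,3-dihydroxy-2-(2-hydroxy-4-methylphenyl)propyl 2-methylpropanoate; 8 (S)-2-methylbutanoic anhydride
Product: 9 (S)-2-hydroxy-2-(2-hydroxy-4-methylphenyl)-3-(2-methylpropanoyloxy)propyl (S)-2-methylbutanoate
Conditions: Novozym 435 (immobilised CAL-B, high loading), 8 (2 equiv), toluene/MTBE, 40 °C; filter, quick chromatography on neutral silica
Reagents that add atoms: none
Why: Lipase-catalysed acyl transfer esterifies only the one remaining primary OH (not the phenol or the tertiary OH) under neutral conditions, so the acyl stereocentre of 8 is carried over unchanged and the carbinol centre is not scrambled by acyl migration; the descriptor changes from R to S only because the CIP priorities of the two arms swap.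

**Compound list**
1 | methyl 2-hydroxy-4-methylbenzoate (methyl 4-methylsalicylate) | COC(=O)c1ccc(C)cc1O | starting material
2 | (chloromethyl)(isopropoxy)dimethylsilane | CC(C)O[Si](C)(C)CCl | starting material
3 | [(isopropoxydimethylsilyl)methyl]magnesium chloride | CC(C)O[Si](C)(C)C[Mg]Cl | intermediate
4 | 2-(2-hydroxy-4-methylphenyl)-1,3-bis[isopropoxy(dimethyl)silyl]propan-2-ol | CC(C)O[Si](C)(C)CC(O)(C[Si](C)(C)OC(C)C)c1ccc(C)cc1O | intermediate
5 | 2-(2-hydroxy-4-methylphenyl)propane-1,2,3-triol | OCC(O)(CO)c1ccc(C)cc1O | intermediate
6 | 2-methylpropanoic (isobutyric) anhydride | CC(C)C(=O)OC(=O)C(C)C | starting material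
7 | (R)-2,3-dihydroxy-2-(2-hydroxy-4-methylphenyl)propyl 2-methylpropanoate | OC[C@@](O)(COC(=O)C(C)C)c1ccc(C)cc1O | intermediate
8 | (S)-2-methylbutanoic anhydride | CC[C@H](C)C(=O)OC(=O)[C@@H](C)CC | starting material
9 | (S)-2-hydroxy-2-(2-hydroxy-4-methylphenyl)-3-(2-methylpropanoyloxy)propyl (S)-2-methylbutanoate | CC[C@H](C)C(=O)OC[C@@](O)(COC(=O)C(C)C)c1ccc(C)cc1O | target

**Totals**
Total step count: 3. Step 1 is one telescoped operation; 4 is only freed from salts by filtration, not purified.
Longest linear sequence: 3.

**Steps most likely to fail, with fallbacks**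

Step 1 is the riskiest. The second addition may stall at the enolised α-silyl ketone, or 4 may undergo Peterson elimination before oxidation. The fallback sets out from 1 and uses an α-alkoxy organolithium as the hydroxymethyl-anion equivalent instead of the silicon reagent. Benzyloxymethyllithium (from tributyl[(benzyloxy)methyl]stannane and n-BuLi, THF, −78 °C, 3.3 equiv, CeCl3) is added twice to 1 to give 1,3-bis(benzyloxy)-2-(2-hydroxy-4-methylphenyl)propan-2-ol F1, which is stable and can be purified. Neutral hydrogenolysis (H2, Pd(OH)2/C, EtOAc, rt) removes both benzyl groups, and the route is rejoined at 5.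

Step 2 is next. The lipase may select the other enantiotopic arm, or 7 may lose enantiopurity through acyl migration. The fallback sets out from 5 and reverses the order in which the two esters are put on. The same lipase and 8 (1.1 equiv, THF/MTBE, 20 °C) place the chiral acyl group first, on the arm the enzyme prefers, to give (S)-2,3-dihydroxy-2-(2-hydroxy-4-methylphenyl)propyl (S)-2-methylbutanoate F2. Novozym 435 and 6 then isobutyrylate the remaining arm, and the route is rejoined at 9. Any epimer at the carbinol carbon is a diastereomer of 9 and would be removed by preparative HPLC.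

Step 3 is third. Enzymatic acylation of the arm the lipase disfavours, with an α-branched donor, may be too slow. The fallback sets out from 7 and gives up O-selectivity in the acylation. (S)-2-Methylbutanoic acid (2.5 equiv), EDC·HCl and catalytic DMAP in CH2Cl2 at 0 °C acylate both the primary OH and the phenol to give 2-[(S)-2-hydroxy-1-(2-methylpropanoyloxy)-3-[(S)-2-methylbutanoyloxy]propan-2-yl]-5-methylphenyl (S)-2-methylbutanoate F3. The far more reactive aryl ester is then removed by aminolysis with n-butylamine (1.2 equiv, CH2Cl2, 0 °C), which leaves the two alkyl esters alone, and the route is rejoined at 9.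

**Further compounds**
F1 | step 1 | 1,3-bis(benzyloxy)-2-(2-hydroxy-4-methylphenyl)propan-2-ol | Cc1ccc(c(O)c1)C(O)(COCc1ccccc1)COCc1ccccc1
F2 | step 2 | (S)-2,3-dihydroxy-2-(2-hydroxy-4-methylphenyl)propyl (S)-2-methylbutanoate | CC[C@H](C)C(=O)OC[C@@](O)(CO)c1ccc(C)cc1O
F3 | step 3 | 2-[(S)-2-hydroxy-1-(2-methylpropanoyloxy)-3-[(S)-2-methylbutanoyloxy]propan-2-yl]-5-methylphenyl (S)-2-methylbutanoate | CC[C@H](C)C(=O)OC[C@@](O)(COC(=O)C(C)C)c1ccc(C)cc1OC(=O)[C@@H](C)CC
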